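A first-order loss cannot keep its pace while its substrate halves, yet in the elm run the substrate falls to half of its value between 12.0 min and 60.0 min, while the product gains 6.56 mM/min before 40.0 min and 6.97 mM/min after it. So we read the elm run as zero order in substrate, and we freeze its rate.

common to all: gas 51 mM (held)

| flask | substrate | free catalyst | temperature | remark | time |
|---|---|---|---|---|---|
| elm | 0.67 M | 2 mM | 35 °C | run made earlier |  |
| oak | 1.5 M | 2 mM | 50 °C | run made earlier |  |
| beta | 1.0 M | 2.0 mM | 60 °C |  | 20 min |
| delta | 1.0 M | 2.0 mM | 40 °C |  | 80 min |

| run | time / min | product / % | substrate / % |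
|---|---|---|---|
| elm | 4.00 | 2.1 | 95.6 |
| elm | 12.0 | 7.5 | 88.8 |
| elm | 25.0 | 22.6 | 78.2 |
| elm | 40.0 | 34.9 | 63.8 |
| elm | 50.0 | 45.1 | 54.6 |
| elm | 60.0 | 55.7 | 43.9 |
| oak | 2.50 | 1.1 | 99.6 |
| oak | 8.00 | 4.6 | 94.5 |
| oak | 15.0 | 7.8 | 92.0 |
| oak | 25.0 | 13.1 | 85.6 |
| oak | 30.0 | 18.5 | 83.5 |
| oak | 40.0 | 20.6 | 75.4 |

(each reading ± 1 percentage point)

- the analysis behind the earlier runs scatters by 1 percentage point, standard deviation
- at the start none of the gas is in solution

* which of the two ends with the higher amount of product, in percent of the substrate charged ("neither" if they lie within 2 percentage points) (beta / delta / neither)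
* product at the end, in percent of the substrate charged, beta
* product at the end, in percent of the substrate charged, delta

We call the flow the concentration of product made per minute along such a straight stretch, and we read it in two independent ways: from the product gained and from the substrate lost between the second and the last reading. In the elm run these give 6.73 mM/min and 6.27 mM/min, which lie close together. In the oak run they part, at 7.50 mM/min against 8.95 mM/min.

To see which one cheats, we add product and substrate. Their sum must stay near the charge, since the catalyst can hold at most 0.133% of the oak charge. But the last oak pair sums to 96.0%, while the last elm pair sums to 99.6%. We lay that shortfall to the analysis, with its scatter of 1 percentage point per reading, and not to the flask, so we take the mean of each pair: 6.50 mM/min for elm and 8.23 mM/min for oak.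

A straight line in temperature then gives the flow at the temperature of delta, 7.07 mM/min, and 9.38 mM/min for beta, which lies beyond the readings and is held more loosely. Flow times time, over the charge, gives us 56.6% for delta and 18.8% for beta.

The forecast says delta, with 54% for delta and 17% for beta, on the ground that “gas transfer limits the rate, rather than chemistry”.

The flask gives delta: 58.2% for delta and 18.5% for beta.

    partner + catalyst intermediate A → catalyst intermediate B (k = 6.09 /M/s, Ea = 50.0 kJ/mol)
    substrate + free catalyst ⇌ catalyst intermediate A (K = 7.25 /M, k = 20.0 /M/s, Ea = 52.0 kJ/mol, ΔH = −45.0 kJ/mol)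
    catalyst intermediate B ⇌ catalyst intermediate C (K = 38.0, k = 24.6 /s, Ea = 75.0 kJ/mol, ΔH = −54.0 kJ/mol)
    gas ⇌ partner, rate k4*(csat - [partner]) (kL = 0.00356 /s)
    catalyst intermediate C → free catalyst + product (k = 0.267 /s, Ea = 76.0 kJ/mol)
    (constants at 40 °C)

Delta ends ahead of beta because of its longer time, although the flow of beta is the larger: beta given the time of delta stands at 73.8%. The flow carries over to the neighbour that is delta with 0.60 M of substrate: it reckons 94.3%, and that flask reaches 88.5%, with 11% of its substrate left.

Readings and results come from a simulation with made-up constants; the scatter is artificial.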